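**Retrosynthetic overview**
- The polyene is cut at C11=C12 and C11'=C12': two successive Wittig reactions join the symmetrical C10 trienedial to two C15 phosphonium salts that differ only in the configuration at C5.
- Both salts come from one carbinol 8, the methylcerium adduct of a C15 vinylogous ester, made once and divided. Acid transposition, nucleophilic epoxidation and SmI2 opening give the trans-5-hydroxy end; bromohydroxylation of the enol ether and SmI2 debromination give the cis-5-hydroxy end.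
- Key bond C6–C7: the α'-carbon of dimedone ethyl enol ether is made electrophilic as its bromide and coupled with a dienylzirconium under enantioconvergent nickel catalysis. This sets C6 (S) for both ends.
- No ring is formed: both six-membered rings are bought as dimedone ethyl enol ether.

Assumption: the (S,S)-bis(oxazoline) ligand in step 3 gives the 6S product (otherwise its commercial antipode is used), and 1, 3 and 16 are bought as catalogue items (1 and 16 as pure E isomers).
Abbreviation: TBSO = tert-butyl(dimethyl)silyloxy.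

Step 1
Reactants: 1 (2E)-3-methylpent-2-en-4-yn-1-ol
Product: 2 tert-butyl(dimethyl){[(2E)-3-methylpent-2-en-4-yn-1-yl]oxy}silane
Conditions: TBSCl, imidazole, CH2Cl2, 0 °C to rt
Reagents that add atoms: tert-butyldimethylsilyl chloride CC(C)(C)[Si](C)(C)Cl
Why: Imidazole-promoted silylation of a primary alcohol masks the OH against the zirconium hydride and organocerium reagents, and the silyl ether is later lost without an extra step when the phosphonium salts are made.

Step 2
Reactants: 3 3-ethoxy-5,5-dimethylcyclohex-2-en-1-one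
Product: 5 rac-6-bromo-3-ethoxy-5,5-dimethylcyclohex-2-en-1-one, via lithium dienolate 4 (not isolated)
Conditions: LiN(iPr)2, THF, −78 °C; then NBS, −78 °C; NH4Cl work-up
Reagents that add atoms: N-bromosuccinimide O=C1CCC(=O)N1Br
Why: Kinetic deprotonation of a vinylogous ester occurs only at the α'-CH2 (Stork–Danheiser regiochemistry), and electrophilic α-bromination of the dienolate turns that normally nucleophilic carbon into an electrophilic one.

Step 3
Reactants: 2 tert-butyl(dimethyl){[(2E)-3-methylpent-2-en-4-yn-1-yl]oxy}silane; 5 rac-6-bromo-3-ethoxy-5,5-dimethylcyclohex-2-en-1-one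
Product: 7 (6S)-6-[(1E,3E)-5-(TBSO)-3-methylpenta-1,3-dien-1-yl]-3-ethoxy-5,5-dimethylcyclohex-2-en-1-one, via dienylzirconocene 6 (not isolated)
Conditions: 2, Cp2Zr(H)Cl (1.2 equiv), THF, rt, 1 h; then 5, NiCl2·(MeOCH2CH2OMe) (5 mol %), (S,S)-2,2'-(propane-2,2-diyl)bis(4-phenyl-4,5-dihydro-1,3-oxazole) (6.5 mol %), DME/THF, 10 °C, 24 h
Reagents that add atoms: none
Why: Proposed new method: syn-hydrozirconation of the terminal alkyne gives the (E,E)-dienylzirconium; the nickel/bis(oxazoline) catalyst abstracts bromine from either enantiomer of 5 to give a planar α-keto radical, stabilised by the vinylogous ester carbonyl, which recombines with the chiral alkenylnickel species formed by transmetalation, and reductive elimination forges C6–C7 and sets C6 (S) under catalyst control, the radical path tolerating the adjacent quaternary carbon where an SN2 displacement would not; the closest known reaction type is the nickel-catalysed stereoconvergent Negishi-type alkenylation of racemic acyclic α-bromo ketones with alkenylzirconium reagents, here extended to a cyclic α'-bromo vinylogous ester.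

Step 4
Reactants: 7 (6S)-6-[(1E,3E)-5-(TBSO)-3-methylpenta-1,3-dien-1-yl]-3-ethoxy-5,5-dimethylcyclohex-2-en-1-one
Product: 8 (1S,6S)-6-[(1E,3E)-5-(TBSO)-3-methylpenta-1,3-dien-1-yl]-3-ethoxy-1,5,5-trimethylcyclohex-2-en-1-ol
Conditions: MeLi, CeCl3, THF, −78 °C; aq NaHCO3 work-up, dry over K2CO3; crude 8 used at once, one half in step 5 and one half in step 8
Reagents that add atoms: methyllithium C[Li]
Why: In this organocerium 1,2-addition the weakly basic reagent attacks the vinylogous ester carbonyl without deprotonating the acidic C6–H, the methyl group enters anti to the neighbouring C6 dienyl chain (1,2-induction as in 2-substituted cyclohexanones) so that OH ends up cis to the chain, and the bicarbonate work-up keeps the acid-labile carbinol intact for both branches.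

Step 5
Reactants: 8 (1S,6S)-6-[(1E,3E)-5-(TBSO)-3-methylpenta-1,3-dien-1-yl]-3-ethoxy-1,5,5-trimethylcyclohex-2-en-1-ol
Product: 9 (4S)-4-[(1E,3E)-5-(TBSO)-3-methylpenta-1,3-dien-1-yl]-3,5,5-trimethylcyclohex-2-en-1-one
Conditions: 0.5 M HCl, THF, 0 °C, 15 min
Reagents that add atoms: water O
Why: Brief dilute acid effects the Stork–Danheiser transposition (enol ether hydrolysis and loss of the tertiary allylic hydroxyl) to the 4-substituted isophorone, and the chain-bearing stereocentre survives as it does in the standard preparation of enantioenriched 4-substituted cyclohexenones.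

Step 6
Reactants: 9 (4S)-4-[(1E,3E)-5-(TBSO)-3-methylpenta-1,3-dien-1-yl]-3,5,5-trimethylcyclohex-2-en-1-one
Product: 10 (1R,5S,6R)-5-[(1E,3E)-5-(TBSO)-3-methylpenta-1,3-dien-1-yl]-4,4,6-trimethyl-7-oxabicyclo[4.1.0]heptan-2-one
Conditions: 30% H2O2 (10 equiv), LiOH (0.2 equiv), MeOH, 0 °C
Reagents that add atoms: hydrogen peroxide OO
Why: In this Weitz–Scheffer nucleophilic epoxidation the hydroperoxide anion adds axially to the β-carbon anti to the pseudoaxial dienyl chain on the neighbouring carbon, so the epoxide forms trans to the chain, while the large excess of H2O2 holds the basicity low enough to spare the γ-stereocentre and the electron-rich diene is inert.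

Step 7
Reactants: 10 (1R,5S,6R)-5-[(1E,3E)-5-(TBSO)-3-methylpenta-1,3-dien-1-yl]-4,4,6-trimethyl-7-oxabicyclo[4.1.0]heptan-2-one
Product: 11 (3S,4S)-4-[(1E,3E)-5-(TBSO)-3-methylpenta-1,3-dien-1-yl]-3-hydroxy-3,5,5-trimethylcyclohexan-1-one
Conditions: SmI2 (2.2 equiv), THF/MeOH, −90 °C
Reagents that add atoms: none
Why: SmI2 reduction of an α,β-epoxy ketone cleaves only the Cα–O bond through the ketyl, so the tertiary C–O bond and its configuration survive and the β-hydroxy ketone with OH trans to the chain results without elimination.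

Step 8
Reactants: 8 (1S,6S)-6-[(1E,3E)-5-(TBSO)-3-methylpenta-1,3-dien-1-yl]-3-ethoxy-1,5,5-trimethylcyclohex-2-en-1-ol
Product: 12 (2RS,3S,4S)-2-bromo-4-[(1E,3E)-5-(TBSO)-3-methylpenta-1,3-dien-1-yl]-3-hydroxy-3,5,5-trimethylcyclohexan-1-one
Conditions: NBS (1.05 equiv), NaHCO3, THF/H2O, −20 °C
Reagents that add atoms: N-bromosuccinimide O=C1CCC(=O)N1Br; water O
Why: In this bromohydroxylation (halohydrin-type electrophilic addition) the enol ether takes up bromine much faster than the diene, water captures the oxocarbenium ion and the hemiketal loses ethanol, which unveils the ketone under buffered neutral conditions and keeps the tertiary alcohol that acid hydrolysis would eliminate, the configuration at the new C–Br carbon being of no consequence.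

Step 9
Reactants: 12 (2RS,3S,4S)-2-bromo-4-[(1E,3E)-5-(TBSO)-3-methylpenta-1,3-dien-1-yl]-3-hydroxy-3,5,5-trimethylcyclohexan-1-one
Product: 13 (3R,4S)-4-[(1E,3E)-5-(TBSO)-3-methylpenta-1,3-dien-1-yl]-3-hydroxy-3,5,5-trimethylcyclohexan-1-one
Conditions: SmI2 (2.2 equiv), THF/MeOH, −78 °C; chromatography
Reagents that add atoms: none
Why: Reductive dehalogenation of an α-bromo ketone by SmI2 gives the samarium enolate, which is protonated by methanol at low temperature before it can expel the β-hydroxyl (the same type of enolate as in step 7), so both bromo epimers converge on the cis β-hydroxy ketone and any minor carbinol epimer carried from step 4 is removed here.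

Step 10
Reactants: 11 (3S,4S)-4-[(1E,3E)-5-(TBSO)-3-methylpenta-1,3-dien-1-yl]-3-hydroxy-3,5,5-trimethylcyclohexan-1-one
Product: 14 {(2E,4E)-5-[(1S,2S)-2-hydroxy-2,6,6-trimethyl-4-oxocyclohexyl]-3-methylpenta-2,4-dien-1-yl}(triphenyl)phosphonium bromide
Conditions: PPh3·HBr (1.05 equiv), MeOH, 0 °C to rt; crystallise the E,E salt
Reagents that add atoms: triphenylphosphine hydrobromide Br.c1ccc(cc1)P(c1ccccc1)c1ccccc1
Why: Acidic methanolysis of the allylic silyl ether followed by substitution of the dienylic alcohol by triphenylphosphine at the terminal carbon is the classical preparation of C15 Wittig salts, and the weakly acidic medium at room temperature is expected to leave the tertiary β-hydroxy ketone intact.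

Step 11
Reactants: 13 (3R,4S)-4-[(1E,3E)-5-(TBSO)-3-methylpenta-1,3-dien-1-yl]-3-hydroxy-3,5,5-trimethylcyclohexan-1-one
Product: 15 {(2E,4E)-5-[(1S,2R)-2-hydroxy-2,6,6-trimethyl-4-oxocyclohexyl]-3-methylpenta-2,4-dien-1-yl}(triphenyl)phosphonium bromide
Conditions: PPh3·HBr (1.05 equiv), MeOH, 0 °C to rt; crystallise the E,E salt
Reagents that add atoms: triphenylphosphine hydrobromide Br.c1ccc(cc1)P(c1ccccc1)c1ccccc1
Why: The same desilylation and phosphonium salt formation as in step 10, applied to the cis series, with no stereocentre involved.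

Step 12
Reactants: 14 {(2E,4E)-5-[(1S,2S)-2-hydroxy-2,6,6-trimethyl-4-oxocyclohexyl]-3-methylpenta-2,4-dien-1-yl}(triphenyl)phosphonium bromide; 16 (2E,4E,6E)-2,7-dimethylocta-2,4,6-trienedial
Product: 18 (2E,4E,6E,8E,10E,12E)-13-[(1S,2S)-2-hydroxy-2,6,6-trimethyl-4-oxocyclohexyl]-2,7,11-trimethyltrideca-2,4,6,8,10,12-hexaenal, via ylide 17 (not isolated)
Conditions: 16 (3 equiv), 1,2-epoxybutane/EtOH, 70 °C, slow addition of 14; excess 16 recovered
Reagents that add atoms: none
Why: Wittig olefination under neutral, epoxide-buffered conditions spares the base-sensitive β-hydroxy ketone, the excess dialdehyde (more electrophilic than the longer mono-olefinated product) secures mono-olefination, and the new disubstituted double bond equilibrates to E on heating.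

Step 13
Reactants: 18 (2E,4E,6E,8E,10E,12E)-13-[(1S,2S)-2-hydroxy-2,6,6-trimethyl-4-oxocyclohexyl]-2,7,11-trimethyltrideca-2,4,6,8,10,12-hexaenal; 15 {(2E,4E)-5-[(1S,2R)-2-hydroxy-2,6,6-trimethyl-4-oxocyclohexyl]-3-methylpenta-2,4-dien-1-yl}(triphenyl)phosphonium bromide
Product: 20 (5S,6S,5'R,6'S)-5,5'-dihydroxy-5,6,5',6'-tetrahydro-β,β-carotene-3,3'-dione, via ylide 19 (not isolated)
Conditions: 15 (1.2 equiv), 1,2-epoxybutane/EtOH, 70 °C; then heptane, 90 °C (Z to E), crystallise, dark, argon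
Reagents that add atoms: none
Why: The second neutral Wittig olefination attaches the cis end to the free aldehyde, the sterically hindered 11-cis isomers relax thermally to the all-E polyene, and none of the four stereocentres is touched.

**Compound list**
1 | (2E)-3-methylpent-2-en-4-yn-1-ol | C#C/C(C)=C/CO | starting material
2 | tert-butyl(dimethyl){[(2E)-3-methylpent-2-en-4-yn-1-yl]oxy}silane | C#C/C(C)=C/CO[Si](C)(C)C(C)(C)C | intermediate
3 | 3-ethoxy-5,5-dimethylcyclohex-2-en-1-one (dimedone ethyl enol ether) | CCOC1=CC(=O)CC(C)(C)C1 | starting material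
4 | lithium 5-ethoxy-3,3-dimethylcyclohexa-1,5-dien-1-olate | [Li]OC1=CC(C)(C)CC(OCC)=C1 | intermediate (not isolated)
5 | rac-6-bromo-3-ethoxy-5,5-dimethylcyclohex-2-en-1-one | CCOC1=CC(=O)C(Br)C(C)(C)C1 | intermediate
6 | chlorobis(cyclopentadienyl)[(1E,3E)-5-{[tert-butyl(dimethyl)silyl]oxy}-3-methylpenta-1,3-dien-1-yl]zirconium | CC(C)(C)[Si](C)(C)OC/C=C(C)/C=C/[Zr](Cl)(C1C=CC=C1)C1C=CC=C1 | intermediate (not isolated)
7 | (6S)-6-[(1E,3E)-5-{[tert-butyl(dimethyl)silyl]oxy}-3-methylpenta-1,3-dien-1-yl]-3-ethoxy-5,5-dimethylcyclohex-2-en-1-one | CC(C)(C)[Si](C)(C)OC/C=C(C)/C=C/[C@H]1C(C)(C)CC(OCC)=CC1=O | intermediate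
8 | (1S,6S)-6-[(1E,3E)-5-{[tert-butyl(dimethyl)silyl]oxy}-3-methylpenta-1,3-dien-1-yl]-3-ethoxy-1,5,5-trimethylcyclohex-2-en-1-ol (OH cis to the dienyl chain) | CC(C)(C)[Si](C)(C)OC/C=C(C)/C=C/[C@H]1C(C)(C)CC(OCC)=C[C@@]1(C)O | intermediate
9 | (4S)-4-[(1E,3E)-5-{[tert-butyl(dimethyl)silyl]oxy}-3-methylpenta-1,3-dien-1-yl]-3,5,5-trimethylcyclohex-2-en-1-one | CC(C)(C)[Si](C)(C)OC/C=C(C)/C=C/[C@H]1C(C)(C)CC(=O)C=C1C | intermediate
10 | (1R,5S,6R)-5-[(1E,3E)-5-{[tert-butyl(dimethyl)silyl]oxy}-3-methylpenta-1,3-dien-1-yl]-4,4,6-trimethyl-7-oxabicyclo[4.1.0]heptan-2-one (epoxide trans to the dienyl chain) | CC(C)(C)[Si](C)(C)OC/C=C(C)/C=C/[C@H]1C(C)(C)CC(=O)[C@@H]2O[C@@]21C | intermediate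
11 | (3S,4S)-4-[(1E,3E)-5-{[tert-butyl(dimethyl)silyl]oxy}-3-methylpenta-1,3-dien-1-yl]-3-hydroxy-3,5,5-trimethylcyclohexan-1-one (OH trans to the chain) | CC(C)(C)[Si](C)(C)OC/C=C(C)/C=C/[C@H]1C(C)(C)CC(=O)C[C@]1(C)O | intermediate
12 | (2RS,3S,4S)-2-bromo-4-[(1E,3E)-5-{[tert-butyl(dimethyl)silyl]oxy}-3-methylpenta-1,3-dien-1-yl]-3-hydroxy-3,5,5-trimethylcyclohexan-1-one (both C2 epimers) | CC(C)(C)[Si](C)(C)OC/C=C(C)/C=C/[C@H]1C(C)(C)CC(=O)C(Br)[C@@]1(C)O | intermediate
13 | (3R,4S)-4-[(1E,3E)-5-{[tert-butyl(dimethyl)silyl]oxy}-3-methylpenta-1,3-dien-1-yl]-3-hydroxy-3,5,5-trimethylcyclohexan-1-one (OH cis to the chain) | CC(C)(C)[Si](C)(C)OC/C=C(C)/C=C/[C@H]1C(C)(C)CC(=O)C[C@@]1(C)O | intermediate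
14 | {(2E,4E)-5-[(1S,2S)-2-hydroxy-2,6,6-trimethyl-4-oxocyclohexyl]-3-methylpenta-2,4-dien-1-yl}(triphenyl)phosphonium bromide | c2ccccc2[P+](c3ccccc3)(c4ccccc4)C/C=C(C)/C=C/[C@H]1C(C)(C)CC(=O)C[C@]1(C)O.[Br-] | intermediate
15 | {(2E,4E)-5-[(1S,2R)-2-hydroxy-2,6,6-trimethyl-4-oxocyclohexyl]-3-methylpenta-2,4-dien-1-yl}(triphenyl)phosphonium bromide | c2ccccc2[P+](c3ccccc3)(c4ccccc4)C/C=C(C)/C=C/[C@H]1C(C)(C)CC(=O)C[C@@]1(C)O.[Br-] | intermediate
16 | (2E,4E,6E)-2,7-dimethylocta-2,4,6-trienedial | O=C/C(C)=C/C=C/C=C(C)/C=O | starting material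
17 | ylide of 14: (3S,4S)-3-hydroxy-3,5,5-trimethyl-4-[(1E,3E)-3-methyl-5-(triphenylphosphoranylidene)penta-1,3-dien-1-yl]cyclohexan-1-one | c2ccccc2[P+](c3ccccc3)(c4ccccc4)[CH-]/C=C(C)/C=C/[C@H]1C(C)(C)CC(=O)C[C@]1(C)O | intermediate (not isolated)
18 | (2E,4E,6E,8E,10E,12E)-13-[(1S,2S)-2-hydroxy-2,6,6-trimethyl-4-oxocyclohexyl]-2,7,11-trimethyltrideca-2,4,6,8,10,12-hexaenal | O=C/C(C)=C/C=C/C=C(C)/C=C/C=C(C)/C=C/[C@H]1C(C)(C)CC(=O)C[C@]1(C)O | intermediate
19 | ylide of 15: (3R,4S)-3-hydroxy-3,5,5-trimethyl-4-[(1E,3E)-3-methyl-5-(triphenylphosphoranylidene)penta-1,3-dien-1-yl]cyclohexan-1-one | c2ccccc2[P+](c3ccccc3)(c4ccccc4)[CH-]/C=C(C)/C=C/[C@H]1C(C)(C)CC(=O)C[C@@]1(C)O | intermediate (not isolated)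
20 | (5S,6S,5'R,6'S)-5,5'-dihydroxy-5,6,5',6'-tetrahydro-β,β-carotene-3,3'-dione | CC(/C=C/C=C(C)/C=C/[C@H]1C(C)(C)CC(=O)C[C@]1(C)O)=C\C=C\C=C(C)\C=C\C=C(C)\C=C\[C@H]1C(C)(C)CC(=O)C[C@@]1(C)O | target

**Step count and risks**
Total step count: 13.
Longest linear sequence: 9 steps (3 → 5 → 7 → 8 → 9 → 10 → 11 → 14 → 18 → 20).

Steps most likely to fail:

Step 3. The bromide sits next to a quaternary carbon, and the catalyst has not been shown on a cyclic α'-bromo vinylogous ester, so yield or enantioselectivity may be poor. The fallback sets out from 3 and 2 and comes back at 7.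
- Trifluoroacetylation of the lithium enolate of 3 (LiN(SiMe3)2, THF, −78 °C; CF3CO2CH2CF3) gives 3-ethoxy-5,5-dimethyl-6-(trifluoroacetyl)cyclohex-2-en-1-one F1, which is not isolated.
- Detrifluoroacetylative diazo transfer (MsN3, Et3N, H2O, MeCN, rt) turns it into 6-diazo-3-ethoxy-5,5-dimethylcyclohex-2-en-1-one F2.
- Hydroboration of 2 with catecholborane (neat, 70 °C) gives 2-[(1E,3E)-5-{[tert-butyl(dimethyl)silyl]oxy}-3-methylpenta-1,3-dien-1-yl]-1,3,2-benzodioxaborole F3.
- Hydrolysis with water gives [(1E,3E)-5-{[tert-butyl(dimethyl)silyl]oxy}-3-methylpenta-1,3-dien-1-yl]boronic acid F4.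
- Heating F2 with F4 (toluene, iPr2NH, 90 °C) joins C6 to C7 without a metal, by boron ate-complex formation at the diazo carbon, 1,2-alkenyl shift with loss of N2 and protonation of the boron enolate.
- The product is racemic; preparative HPLC on an amylose phase gives 7, and its mirror image (6R)-6-[(1E,3E)-5-{[tert-butyl(dimethyl)silyl]oxy}-3-methylpenta-1,3-dien-1-yl]-3-ethoxy-5,5-dimethylcyclohex-2-en-1-one F5 is racemised with DBU and recycled.

Step 6. The enone is hindered, and its γ-hydrogen (allylic to the diene) could be removed by base, which would erode the only stereocentre before the epoxide forms. The fallback sets out from 9 and comes back at 11, bypassing 10 and step 7. Copper-catalysed conjugate borylation (B2pin2, CuCl, bis[2-(diphenylphosphanyl)phenyl] ether, catalytic NaOtBu, MeOH, THF, rt) adds boron anti to the dienyl chain to give (3R,4R)-4-[(1E,3E)-5-{[tert-butyl(dimethyl)silyl]oxy}-3-methylpenta-1,3-dien-1-yl]-3,5,5-trimethyl-3-(4,4,5,5-tetramethyl-1,3,2-dioxaborolan-2-yl)cyclohexan-1-one F6. Oxidation in the same flask with NaBO3·4H2O, with retention at carbon, gives 11.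

Step 10. The trans β-hydroxy ketone 11 is the more strained C5 epimer, and PPh3·HBr could dehydrate it to the enone or scramble the dienyl unit. The fallback sets out from 11 and comes back at 14 under neutral conditions. Bu4NF buffered with AcOH (THF, 0 °C) gives (3S,4S)-3-hydroxy-4-[(1E,3E)-5-hydroxy-3-methylpenta-1,3-dien-1-yl]-3,5,5-trimethylcyclohexan-1-one F7. Appel bromination of the primary allylic alcohol (CBr4, PPh3, CH2Cl2, −20 °C) gives (3S,4S)-4-[(1E,3E)-5-bromo-3-methylpenta-1,3-dien-1-yl]-3-hydroxy-3,5,5-trimethylcyclohexan-1-one F8. PPh3 in toluene at rt then gives 14.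

**Further compounds**
F1 | step 3 | 3-ethoxy-5,5-dimethyl-6-(trifluoroacetyl)cyclohex-2-en-1-one | CCOC1=CC(=O)C(C(=O)C(F)(F)F)C(C)(C)C1
F2 | step 3 | 6-diazo-3-ethoxy-5,5-dimethylcyclohex-2-en-1-one | CCOC1=CC(=O)C(=[N+]=[N-])C(C)(C)C1
F3 | step 3 | 2-[(1E,3E)-5-{[tert-butyl(dimethyl)silyl]oxy}-3-methylpenta-1,3-dien-1-yl]-1,3,2-benzodioxaborole | CC(C)(C)[Si](C)(C)OC/C=C(C)/C=C/B1Oc2ccccc2O1
F4 | step 3 | [(1E,3E)-5-{[tert-butyl(dimethyl)silyl]oxy}-3-methylpenta-1,3-dien-1-yl]boronic acid | CC(C)(C)[Si](C)(C)OC/C=C(C)/C=C/B(O)O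
F5 | step 3 | (6R)-6-[(1E,3E)-5-{[tert-butyl(dimethyl)silyl]oxy}-3-methylpenta-1,3-dien-1-yl]-3-ethoxy-5,5-dimethylcyclohex-2-en-1-one | CC(C)(C)[Si](C)(C)OC/C=C(C)/C=C/[C@@H]1C(C)(C)CC(OCC)=CC1=O
F6 | step 6 | (3R,4R)-4-[(1E,3E)-5-{[tert-butyl(dimethyl)silyl]oxy}-3-methylpenta-1,3-dien-1-yl]-3,5,5-trimethyl-3-(4,4,5,5-tetramethyl-1,3,2-dioxaborolan-2-yl)cyclohexan-1-one | CC(C)(C)[Si](C)(C)OC/C=C(C)/C=C/[C@H]1C(C)(C)CC(=O)C[C@]1(C)B2OC(C)(C)C(C)(C)O2
F7 | step 10 | (3S,4S)-3-hydroxy-4-[(1E,3E)-5-hydroxy-3-methylpenta-1,3-dien-1-yl]-3,5,5-trimethylcyclohexan-1-one | OC/C=C(C)/C=C/[C@H]1C(C)(C)CC(=O)C[C@]1(C)O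
F8 | step 10 | (3S,4S)-4-[(1E,3E)-5-bromo-3-methylpenta-1,3-dien-1-yl]-3-hydroxy-3,5,5-trimethylcyclohexan-1-one | BrC/C=C(C)/C=C/[C@H]1C(C)(C)CC(=O)C[C@]1(C)O
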